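Ring C (C1–C5) is disconnected at C1–C2, the bond between the cyclobutane CH next to the methyl-bearing C10 and the acetoxy carbon, by an intramolecular Pauson–Khand reaction. The precursor is a ring A cyclopentane fused to a cyclobutene (C1=C5) that carries a propargyl ether on the concave C7 oxygen. One operation forms C1–C2, C2–C3 and C4–C5 and closes ring C as an enone. The step exploits the syn placement of rings A and C on cyclobutane ring B: the C7–O–C15 tether can reach only that face of C1=C5, fixes the regiochemistry, and is later cleaved so that C15 becomes the C4 methyl and C7 the butenolide carbon.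

Key step: step 8

Remark on numbering: ring A = C6–C7–C8–C9–C10 (C8 carries the tiglate); ring B = cyclobutane C1–C5–C6–C10 (C6 carries the lactone oxygen, C10 the methyl C14); ring C = C1–C2–C3–C4–C5 (C2 acetoxy, C4 hydroxy and methyl C15); ring D = butenolide O–C12(=O)–C11=C7–C6 with C13 = CH2OAc on C11. Convex face = the face of H1, H5, C14 and O6; concave face = the face on which rings A and C lie (cis-syn-cis). Compounds 4, 5 and 6 are racemates; their SMILES show the enantiomer that is carried on.

Step 1
Reactants: 1 cyclotene (2-hydroxy-3-methylcyclopent-2-en-1-one)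
Product: 2 3-methyl-2-[(trimethylsilyl)oxy]cyclopent-2-en-1-one
Conditions: TMSCl, Et3N, CH2Cl2, 0 °C to rt
Reagents that add atoms: chlorotrimethylsilane, C[Si](C)(C)Cl
Why: O-silylation of the enolised 1,2-diketone gives a photostable enol ether that carries no activated hydrogen for abstraction by the excited enone.

Step 2
Reactants: 2 silyl enol ether; 3 acetylene
Product: 5 rac-(1R,5R)-1-hydroxy-5-methylbicyclo[3.2.0]hept-6-en-2-one, via silyl ether photoadduct 4 (not isolated)
Conditions: hν (350 nm, Pyrex), acetylene-saturated CH2Cl2, −70 °C; then 1 M HCl, THF, 0 °C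
Reagents that add atoms: none
Why: Enone–alkyne [2+2] photocycloaddition from the enone triplet should give the cis-fused cyclobutene and set C6 and C10 (both ring-fusion centres, necessarily cis) as a racemate, and dilute acid then cleaves the tertiary trimethylsilyl ether.

Step 3
Reactants: 5 racemic hydroxy ketone
Product: 6 rac-(1R,2R,5R)-5-methylbicyclo[3.2.0]hept-6-ene-1,2-diol (trans-diol; C7–OH on the concave face)
Conditions: Me4NBH(OAc)3, MeCN/AcOH, −20 °C
Reagents that add atoms: none
Why: Hydroxyl-directed reduction (Saksena–Evans): the C6 hydroxyl binds boron and delivers hydride to the same (convex) face of the C7 carbonyl, so the new hydroxyl should stand on the concave face, trans to C6–OH.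

Step 4
Reactants: 6 racemic trans-diol
Product: 7 (1R,2R,5R)-1-hydroxy-5-methylbicyclo[3.2.0]hept-6-en-2-yl acetate
Conditions: lipase PS (Burkholderia cepacia, immobilised), vinyl acetate, MTBE, 30 °C, stopped short of half conversion; chromatographic separation from the unreacted diol
Reagents that add atoms: vinyl acetate, C=COC(C)=O
Why: Lipase-catalysed kinetic resolution by transesterification, in which the large/medium substituent model for lipases (C6 large, C8 medium) predicts faster acylation of the (2R) alcohol, while the tertiary hydroxyl is not a substrate.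

Step 5
Reactants: 7 monoacetate
Product: 8 (1R,2R,5R)-5-methyl-1-[(triethylsilyl)oxy]bicyclo[3.2.0]hept-6-en-2-yl acetate
Conditions: TESOTf, 2,6-lutidine, CH2Cl2, −78 to 0 °C
Reagents that add atoms: triethylsilyl trifluoromethanesulfonate, CC[Si](CC)(CC)OS(=O)(=O)C(F)(F)F
Why: Silylation of the tertiary alcohol with a silyl triflate, which later keeps the C6 oxygen out of the etherification, Mitsunobu and enolisation steps.

Step 6
Reactants: 8 silyl ether acetate
Product: 9 (1R,2R,5R)-5-methyl-1-[(triethylsilyl)oxy]bicyclo[3.2.0]hept-6-en-2-ol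
Conditions: K2CO3, MeOH, 0 °C to rt
Reagents that add atoms: none
Why: Base-catalysed transesterification removes the acetate without touching the tertiary silyl ether or any stereocentre.

Step 7
Reactants: 9 alcohol; 10 propargyl bromide
Product: 11 triethyl{[(1R,2R,5R)-5-methyl-2-(prop-2-yn-1-yloxy)bicyclo[3.2.0]hept-6-en-1-yl]oxy}silane
Conditions: NaH, Bu4NI (cat.), THF/DMF, 0 °C to rt
Reagents that add atoms: none
Why: Williamson ether synthesis on the only free alkoxide, the trans relation of O6 and O7 disfavouring silyl migration.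

Step 8
Reactants: 11 enyne
Product: 13 tetracyclic Pauson–Khand enone (C2 ketone; C3=C4; C4–C15H2–O–C7 ether bridge on the concave face; C6 triethylsilyl ether; rings A/B/C cis-syn-cis), via dicobalt hexacarbonyl alkyne complex 12 (not isolated)
Conditions: Co2(CO)8 (1.1 equiv), CH2Cl2, rt; then NMO, 0 °C to rt
Reagents that add atoms: dicobalt octacarbonyl (source of the C2 carbonyl), O=C=[Co](=C=O)(=C=O)(=C=O)[Co](=C=O)(=C=O)(=C=O)=C=O
Why: Pauson–Khand reaction, a cobalt-mediated (2+2+1) cycloaddition: complex 12 loses CO on N-oxide activation, the cyclobutene inserts into the Co–C4 bond (C4–C5), CO inserts into the resulting Co–C1 bond (C1–C2) and reductive elimination closes C2–C3. The closest known reactions are intramolecular Pauson–Khand reactions of 1,7-enynes with ether tethers and intermolecular ones of cyclobutenes, whose strain makes them good alkene partners. Ring C is closed as a cyclopentenone by the (2+2+1) cycloaddition, and the temporary six-membered oxacycle C4–C5–C6–C7–O–C15 by 6-exo insertion. C1 and C5 are set by suprafacial addition to C1=C5 on the only face the C7 oxygen tether can reach, the concave face that carries ring A, which should give the cis-syn-cis array with H1 and H5 on the convex face. The step needs this facial selectivity (an untethered alkyne would approach from the convex face) and the regiochemistry C4 to C5 and CO to C1; both are enforced by the tether, since C4 can bond only to the proximal alkene carbon C5.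

Step 9
Reactants: 13 Pauson–Khand enone
Product: 14 ring-opened ketone (C2 ketone; C4=C15H2 exocyclic methylene; C7–OH on the concave face; C6 triethylsilyl ether)
Conditions: SmI2 (2.2 equiv), THF/MeOH, −78 °C
Reagents that add atoms: none
Why: Two-electron reduction of the enone gives a C4 carbanion that expels the γ-alkoxide (vinylogous reductive cleavage of an α-alkoxy ketone, helped by opening of the bridged ether), and kinetic α-protonation of the samarium dienolate should give the β,γ-unsaturated ketone in which C15 is an exocyclic methylene.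

Step 10
Reactants: 14 ring-opened ketone
Product: 15 diol (C2–OH on the concave face; C7–OH)
Conditions: NaBH4, MeOH, −40 to 0 °C
Reagents that add atoms: none
Why: Hydride should add to C2 from the convex face of the U-shaped cis-syn-cis tricycle, the concave face being shielded by ring A, which places the hydroxyl on the concave face.

Step 11
Reactants: 15 diol
Product: 16 C2 acetate (acetoxy on the convex face; C7–OH free)
Conditions: AcOH, PPh3, DIAD, THF, 0 °C to rt
Reagents that add atoms: acetic acid, CC(=O)O
Why: Mitsunobu reaction: SN2 displacement of the activated C2 oxygen by acetate inverts C2 to the configuration of the target, while the neopentyl-type C7 hydroxyl next to the quaternary C6 should react far more slowly.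

Step 12
Reactants: 16 C2 acetate
Product: 17 C7 ketone
Conditions: Dess–Martin periodinane, NaHCO3, CH2Cl2, rt
Reagents that add atoms: none
Why: Dess–Martin oxidation of the one remaining secondary alcohol under buffered conditions.

Step 13
Reactants: 17 C7 ketone
Product: 20 C6/C8-dihydroxy C7 ketone (C8–OH on the convex face), via triethylsilyl enol ether 18 (not isolated), via C8-silyloxy ketone 19 (not isolated)
Conditions: TESOTf, Et3N, CH2Cl2, −78 to 0 °C; mCPBA (1.0 equiv), NaHCO3, CH2Cl2, −40 °C; HF·pyridine, THF/pyridine, 0 °C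
Reagents that add atoms: 3-chloroperoxybenzoic acid, OOC(=O)c1cccc(Cl)c1; triethylsilyl trifluoromethanesulfonate (kept only in 18 and 19), CC[Si](CC)(CC)OS(=O)(=O)C(F)(F)F
Why: Rubottom oxidation: C8 is the only enolisable position, the electron-rich silyl enol ether should be epoxidised much faster than the 1,1-disubstituted alkene and from the convex face (the other face lies in the cleft towards ring C), and fluoride then removes both silyl groups.

Step 14
Reactants: 20 dihydroxy ketone; 21 tiglic acid
Product: 22 C8 tiglate (C6–OH free; C7 ketone)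
Conditions: 2,4,6-trichlorobenzoyl chloride, Et3N, THF, rt; then 20, DMAP, toluene, rt
Reagents that add atoms: none
Why: Yamaguchi esterification acylates the secondary C8 hydroxyl, the tertiary ring-fusion hydroxyl at C6 being too hindered to compete.

Step 15
Reactants: 23 benzyl 2-(diethoxyphosphoryl)acetate; 24 paraformaldehyde
Product: 25 benzyl 2-(diethoxyphosphoryl)-3-hydroxypropanoate (racemic)
Conditions: (CH2O)n (1.0 equiv), K2CO3 (cat.), THF, rt
Reagents that add atoms: none
Why: Aldol-type hydroxymethylation of the phosphonate-stabilised carbanion, which with one equivalent of formaldehyde and only catalytic weak base should stop before olefination.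

Step 16
Reactants: 25 hydroxymethyl phosphonate
Product: 26 benzyl 3-[(tert-butyldimethylsilyl)oxy]-2-(diethoxyphosphoryl)propanoate
Conditions: TBSCl, imidazole, DMF, 0 °C to rt
Reagents that add atoms: tert-butyldimethylsilyl chloride, CC(C)(C)[Si](C)(C)Cl
Why: Standard silylation of the primary alcohol.

Step 17
Reactants: 26 silyl ether
Product: 27 3-[(tert-butyldimethylsilyl)oxy]-2-(diethoxyphosphoryl)propanoic acid
Conditions: H2 (1 atm), Pd/C, EtOAc, rt
Reagents that add atoms: none
Why: Hydrogenolysis of the benzyl ester leaves the silyl ether and the phosphonate untouched.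

Step 18
Reactants: 22 C8 tiglate; 27 phosphonate acid
Product: 29 butenolide (ring D closed; C13–OSiMe2tBu; C4=C15H2), via phosphonate ester 28 (not isolated)
Conditions: DCC, DMAP (cat.), CH2Cl2, 0 °C to rt; then LiCl, DBU, MeCN, rt
Reagents that add atoms: none
Why: Carbodiimide activation of the phosphonoacetic acid (through a phosphonoketene) should acylate the hindered tertiary C6 hydroxyl, and an intramolecular Horner–Wadsworth–Emmons reaction under Masamune–Roush conditions then forms the tetrasubstituted C7=C11 bond and closes ring D without creating a stereocentre.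

Step 19
Reactants: 29 silyl-protected butenolide
Product: 31 C13 acetate (C4=C15H2 still present), via primary alcohol 30 (not isolated)
Conditions: HF·pyridine, THF/pyridine, 0 °C; then Ac2O, DMAP (cat.), pyridine, 0 °C to rt
Reagents that add atoms: acetic anhydride, CC(=O)OC(C)=O
Why: Fluoride cleaves the primary silyl ether, and the liberated allylic alcohol, the only hydroxyl in the molecule, is then acetylated.

Step 20
Reactants: 31 C13 acetate
Product: 32 target CNP0210373.1
Conditions: Co(acac)2 (cat.), PhSiH3, O2 (1 atm), THF/iPrOH, rt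
Reagents that add atoms: dioxygen, O=O
Why: Mukaiyama hydration: hydrogen-atom transfer from a cobalt hydride to C15 gives the tertiary C4 radical, which O2 should trap on the convex face (hydroxyl convex, methyl concave, Markovnikov), and the electron-rich 1,1-disubstituted alkene should react in preference to the conjugated tri- and tetrasubstituted alkenes.

Compound list
1 | cyclotene (2-hydroxy-3-methylcyclopent-2-en-1-one) | CC1=C(O)C(=O)CC1 | starting material
2 | 3-methyl-2-[(trimethylsilyl)oxy]cyclopent-2-en-1-one | CC1=C(O[Si](C)(C)C)C(=O)CC1 | intermediate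
3 | acetylene | C#C | starting material
4 | rac-(1R,5R)-5-methyl-1-[(trimethylsilyl)oxy]bicyclo[3.2.0]hept-6-en-2-one | C1C[C@]2(C)C=C[C@]2(O[Si](C)(C)C)C1=O | intermediate (not isolated)
5 | rac-(1R,5R)-1-hydroxy-5-methylbicyclo[3.2.0]hept-6-en-2-one | C1C[C@]2(C)C=C[C@]2(O)C1=O | intermediate
6 | rac-(1R,2R,5R)-5-methylbicyclo[3.2.0]hept-6-ene-1,2-diol | C1C[C@]2(C)C=C[C@]2(O)[C@@H]1O | intermediate
7 | (1R,2R,5R)-1-hydroxy-5-methylbicyclo[3.2.0]hept-6-en-2-yl acetate | C1C[C@]2(C)C=C[C@]2(O)[C@@H]1OC(C)=O | intermediate
8 | (1R,2R,5R)-5-methyl-1-[(triethylsilyl)oxy]bicyclo[3.2.0]hept-6-en-2-yl acetate | C1C[C@]2(C)C=C[C@]2(O[Si](CC)(CC)CC)[C@@H]1OC(C)=O | intermediate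
9 | (1R,2R,5R)-5-methyl-1-[(triethylsilyl)oxy]bicyclo[3.2.0]hept-6-en-2-ol | C1C[C@]2(C)C=C[C@]2(O[Si](CC)(CC)CC)[C@@H]1O | intermediate
10 | propargyl bromide (3-bromoprop-1-yne) | C#CCBr | starting material
11 | triethyl{[(1R,2R,5R)-5-methyl-2-(prop-2-yn-1-yloxy)bicyclo[3.2.0]hept-6-en-1-yl]oxy}silane | C1C[C@]2(C)C=C[C@]2(O[Si](CC)(CC)CC)[C@@H]1OCC#C | intermediate
12 | Co2(CO)6 complex of the alkyne of 11 (dicobalt hexacarbonyl bridged by the C3–C4 alkyne) | C1C[C@]2(C)C=C[C@]2(O[Si](CC)(CC)CC)[C@@H]1OCC34[CH]5[Co]3(=C=O)(=C=O)(=C=O)[Co]45(=C=O)(=C=O)=C=O | intermediate (not isolated)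
13 | tetracyclic Pauson–Khand enone: cis-syn-cis rings A/B/C, C2 ketone, C3=C4, C4–C15H2–O–C7 bridge on the concave face, C6–OSiEt3 | C1C[C@]2(C)[C@@H]3C(=O)C=C4CO[C@H]1[C@@]2(O[Si](CC)(CC)CC)[C@H]34 | intermediate
14 | ring-opened ketone: C2 ketone, C4=C15H2, C7–OH concave, C6–OSiEt3 | C1C[C@]2(C)[C@@H]3C(=O)CC(=C)[C@@H]3[C@]2(O[Si](CC)(CC)CC)[C@@H]1O | intermediate
15 | diol: C2–OH concave, C7–OH concave, C4=C15H2, C6–OSiEt3 | C1C[C@]2(C)[C@@H]3[C@H](O)CC(=C)[C@@H]3[C@]2(O[Si](CC)(CC)CC)[C@@H]1O | intermediate
16 | C2 acetate (convex), C7–OH, C4=C15H2, C6–OSiEt3 | C1C[C@]2(C)[C@@H]3[C@@H](OC(C)=O)CC(=C)[C@@H]3[C@]2(O[Si](CC)(CC)CC)[C@@H]1O | intermediate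
17 | C7 ketone with C2 acetate, C4=C15H2, C6–OSiEt3 | C1C[C@]2(C)[C@@H]3[C@@H](OC(C)=O)CC(=C)[C@@H]3[C@]2(O[Si](CC)(CC)CC)C1=O | intermediate
18 | C7 triethylsilyl enol ether (C7=C8) of 17 | C=1C[C@]2(C)[C@@H]3[C@@H](OC(C)=O)CC(=C)[C@@H]3[C@]2(O[Si](CC)(CC)CC)C=1O[Si](CC)(CC)CC | intermediate (not isolated)
19 | C8 triethylsilyloxy (convex) C7 ketone, C6–OSiEt3 | CC[Si](CC)(CC)O[C@H]1C[C@]2(C)[C@@H]3[C@@H](OC(C)=O)CC(=C)[C@@H]3[C@]2(O[Si](CC)(CC)CC)C1=O | intermediate (not isolated)
20 | C6,C8-dihydroxy C7 ketone (C8–OH convex), C2 acetate, C4=C15H2 | O[C@H]1C[C@]2(C)[C@@H]3[C@@H](OC(C)=O)CC(=C)[C@@H]3[C@]2(O)C1=O | intermediate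
21 | tiglic acid ((E)-2-methylbut-2-enoic acid) | C/C=C(\C)C(=O)O | starting material
22 | C8 tiglate, C6–OH, C7 ketone, C2 acetate, C4=C15H2 | C/C=C(\C)C(=O)O[C@H]1C[C@]2(C)[C@@H]3[C@@H](OC(C)=O)CC(=C)[C@@H]3[C@]2(O)C1=O | intermediate
23 | benzyl 2-(diethoxyphosphoryl)acetate | CCOP(=O)(CC(=O)OCc1ccccc1)OCC | starting material
24 | paraformaldehyde (as formaldehyde) | C=O | starting material
25 | benzyl 2-(diethoxyphosphoryl)-3-hydroxypropanoate (racemic) | CCOP(=O)(OCC)C(CO)C(=O)OCc1ccccc1 | intermediate
26 | benzyl 3-[(tert-butyldimethylsilyl)oxy]-2-(diethoxyphosphoryl)propanoate (racemic) | CCOP(=O)(OCC)C(CO[Si](C)(C)C(C)(C)C)C(=O)OCc1ccccc1 | intermediate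
27 | 3-[(tert-butyldimethylsilyl)oxy]-2-(diethoxyphosphoryl)propanoic acid (racemic) | CCOP(=O)(OCC)C(CO[Si](C)(C)C(C)(C)C)C(=O)O | intermediate
28 | C6 ester of 22 with acid 27 (both epimers at the phosphonate carbon) | C/C=C(\C)C(=O)O[C@H]1C[C@]2(C)[C@@H]3[C@@H](OC(C)=O)CC(=C)[C@@H]3[C@]2(OC(=O)C(CO[Si](C)(C)C(C)(C)C)P(=O)(OCC)OCC)C1=O | intermediate (not isolated)
29 | butenolide with C13–OSiMe2tBu, C8 tiglate, C2 acetate, C4=C15H2 | C/C=C(\C)C(=O)O[C@H]1C[C@]2(C)[C@@H]3[C@@H](OC(C)=O)CC(=C)[C@@H]3[C@@]23OC(=O)C(CO[Si](C)(C)C(C)(C)C)=C13 | intermediate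
30 | butenolide with C13–OH, C8 tiglate, C2 acetate, C4=C15H2 | C/C=C(\C)C(=O)O[C@H]1C[C@]2(C)[C@@H]3[C@@H](OC(C)=O)CC(=C)[C@@H]3[C@@]23OC(=O)C(CO)=C13 | intermediate (not isolated)
31 | butenolide with C13 acetate, C8 tiglate, C2 acetate, C4=C15H2 | C/C=C(\C)C(=O)O[C@H]1C[C@]2(C)[C@@H]3[C@@H](OC(C)=O)CC(=C)[C@@H]3[C@@]23OC(=O)C(COC(C)=O)=C13 | intermediate
32 | CNP0210373.1 | C/C=C(\C)C(=O)O[C@H]1C[C@]2(C)[C@@H]3[C@@H](OC(C)=O)C[C@@](C)(O)[C@@H]3[C@@]23OC(=O)C(COC(C)=O)=C13 | target

Total step count: 20. Longest linear sequence: 17 steps (steps 1–14 and 18–20); steps 15–17 make the phosphonate acid 27 on a side branch.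

Steps most likely to fail

Step 8. The cobalt-bound alkyne may fail to insert the cyclobutene on the concave face, because the bridged tetracycle is strained, and then decomplex or react intermolecularly. The fallback sets out from 11: Ni(cod)2 (zerovalent nickel, one equivalent), PBu3 and 2,6-dimethylphenyl isocyanide in DMF at rt to 50 °C. Oxidative cyclisation of alkyne and cyclobutene at a single nickel centre, again on the tethered face, then isocyanide insertion into the Ni–C1 bond and reductive elimination, should give the N-(2,6-dimethylphenyl) imine of 13 F1. Hydrolysis with aqueous oxalic acid in THF returns to the route at 13.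

Step 18. Acylation of the hindered tertiary α-ketol may be slow enough for acyloin rearrangement (ring expansion of ring B) to intervene, or the phosphonate carbanion may lose its silyloxy group by β-elimination. The fallback sets out from 22 and builds the phosphonate on the substrate. Bromoacetyl bromide and pyridine in CH2Cl2 at −20 °C give the C6 bromoacetate of 22 F2. P(OEt)3 at 90 °C (Arbuzov reaction) gives the C6 (diethoxyphosphoryl)acetate of 22 F3. Aqueous formaldehyde (one equivalent) and K2CO3 in THF at 0 °C then hydroxymethylate the phosphonate carbanion, and the adduct closes by intramolecular Horner–Wadsworth–Emmons reaction to the hydroxymethyl butenolide 30, where the route is rejoined before the acetylation of step 19.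

Step 11. The activated concave C2 hydroxyl may eliminate to the ring C alkene instead of being displaced. The fallback sets out from ketone 14: Li in liquid NH3/THF at −78 °C, then NH4Cl. This dissolving-metal reduction under thermodynamic control should place the hydroxyl on the convex face and give the C2 convex-face alcohol F4. Ac2O in pyridine at 0 °C acetylates this unhindered hydroxyl in preference to the neopentyl-type C7–OH and returns to the route at 16.

Further compounds
F1 | step 8 | N-(2,6-dimethylphenyl) imine of 13 | C1C[C@]2(C)[C@@H]3C(=Nc5c(C)cccc5C)C=C4CO[C@H]1[C@@]2(O[Si](CC)(CC)CC)[C@H]34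
F2 | step 18 | C6 bromoacetate of 22 | C/C=C(\C)C(=O)O[C@H]1C[C@]2(C)[C@@H]3[C@@H](OC(C)=O)CC(=C)[C@@H]3[C@]2(OC(=O)CBr)C1=O
F3 | step 18 | C6 (diethoxyphosphoryl)acetate of 22 | C/C=C(\C)C(=O)O[C@H]1C[C@]2(C)[C@@H]3[C@@H](OC(C)=O)CC(=C)[C@@H]3[C@]2(OC(=O)CP(=O)(OCC)OCC)C1=O
F4 | step 11 | C2 convex-face alcohol (C2 epimer of 15) | C1C[C@]2(C)[C@@H]3[C@@H](O)CC(=C)[C@@H]3[C@]2(O[Si](CC)(CC)CC)[C@@H]1O
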